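**Retrosynthetic overview**
- Feature: ring B carries three contiguous substituted carbons, C1' (bonded to C2 of pyranone ring C), C2' (OH) and C3' (OH). A 3-alkoxybenzyne delivers this 1,2,3-array when a carbon nucleophile and then an oxygen electrophile are added across its triple bond.
- Last disconnection: 5-OH and 3'-OH come from a 5-methyl ether and a 3'-benzyl ether cleaved by BCl3. The 3-, 7- and 8-methyl ethers are kept.
- Key disconnection: C2-C1' and C2'-O are cut together. This gives 3,5,7,8-tetramethoxychromone (used as its C2-magnesium derivative) and 3-(benzyloxy)benzyne (from 3-(benzyloxy)-2-iodophenyl triflate).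
- Precursors: for the chromone, 1,2,3,5-tetramethoxybenzene supplies ring A, a methoxyacetic Weinreb amide supplies C4, C3 and 3-OMe, and DMF dimethyl acetal supplies C2. The aryne precursor comes from 2-iodoresorcinol by monobenzylation and triflation.
- Ring order: rings A and B are bought. Ring C is the only ring formed (step 3), before the inter-ring bond is made.

Key step: step 6

Remark on the chemistry: the methoxyacetyl unit is introduced as its Weinreb amide onto an aryllithium. Methoxyacetyl chloride with AlCl3 is avoided because that acylium ion readily loses CO and then alkylates electron-rich arenes. The target has no stereocentre.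

**Step 1**
Reactants: 1 1,2,3,5-tetramethoxybenzene; 2 N,2-dimethoxy-N-methylacetamide
Product: 4 2-methoxy-1-(2,3,4,6-tetramethoxyphenyl)ethan-1-one, via (2,3,4,6-tetramethoxyphenyl)lithium 3 (not isolated)
Conditions: n-BuLi, THF, 0 °C; then 2, −78 → 0 °C; 1 M aq HCl
Reagents that add atoms: n-butyllithium, [Li]CCCC (lithium in 3 only)
Why: Directed ortho-lithiation removes the only kind of ring proton, which sits between two methoxy groups, and the Weinreb ketone synthesis then stops at the ketone because the N-methoxy-N-methyl amide adduct does not collapse until the acid quench.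

**Step 2**
Reactants: 4 2-methoxy-1-(2,3,4,6-tetramethoxyphenyl)ethan-1-one
Product: 5 1-(2-hydroxy-3,4,6-trimethoxyphenyl)-2-methoxyethan-1-one
Conditions: BCl3 (1.1 equiv), CH2Cl2, −78 → 0 °C; then H2O
Reagents that add atoms: none
Why: Chelation-directed Lewis acid demethylation: boron bridges the ketone oxygen and an ortho methoxy oxygen and chloride removes the methyl group, and of the two ortho ethers the one at C2 should be cleaved because the neighbouring 3-methoxy group twists it out of the ring plane, which makes its oxygen more basic and its loss strain-relieving, while one equivalent of BCl3 at low temperature should leave the side-chain, 3-, 4- and 6-methyl ethers alone.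

**Step 3**
Reactants: 5 1-(2-hydroxy-3,4,6-trimethoxyphenyl)-2-methoxyethan-1-one
Product: 7 3,5,7,8-tetramethoxy-4H-chromen-4-one, via enaminone 6 (not isolated)
Conditions: Me2NCH(OMe)2, toluene, 100 °C; then AcOH, 80 °C
Reagents that add atoms: N,N-dimethylformamide dimethyl acetal, COC(OC)N(C)C
Why: Condensation of the activated CH2 with the amide acetal gives enaminone 6, and acid-promoted intramolecular oxa-Michael addition of the phenol followed by loss of dimethylamine closes ring C, the standard formylative chromone and isoflavone closure of ortho-hydroxyaryl ketones.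

**Step 4**
Reactants: 8 2-iodoresorcinol
Product: 9 3-(benzyloxy)-2-iodophenol
Conditions: BnBr (1.0 equiv), K2CO3, acetone, reflux
Reagents that add atoms: benzyl bromide, BrCc1ccccc1
Why: Williamson ether synthesis on a symmetrical diol, so that one equivalent of benzyl bromide should give the monoether as the main component of a statistical mixture from which diol and diether are separated by chromatography.

**Step 5**
Reactants: 9 3-(benzyloxy)-2-iodophenol
Product: 10 3-(benzyloxy)-2-iodophenyl trifluoromethanesulfonate
Conditions: Tf2O, pyridine, CH2Cl2, 0 °C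
Reagents that add atoms: trifluoromethanesulfonic anhydride, O=S(=O)(OS(=O)(=O)C(F)(F)F)C(F)(F)F
Why: Routine O-sulfonylation of a phenol with triflic anhydride and pyridine, to which the aryl iodide and the benzyl ether are inert.

**Step 6**
Reactants: 7 3,5,7,8-tetramethoxy-4H-chromen-4-one; 10 3-(benzyloxy)-2-iodophenyl trifluoromethanesulfonate
Product: 15 2-[3-(benzyloxy)-2-hydroxyphenyl]-3,5,7,8-tetramethoxy-4H-chromen-4-one, via C2-chloromagnesio chromone 11 (not isolated), via 3-(benzyloxy)benzyne 12 (not isolated), via C2'-arylmagnesium chloride 13 (not isolated), via dimethyl arylboronate 14 (not isolated)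
Conditions: 7, TMPMgCl·LiCl (1.05 equiv), THF, −40 °C; 10 (1.2 equiv), then Me3SiCH2MgCl (1.2 equiv, slow addition), −78 → 0 °C; B(OMe)3, −78 °C → rt; 30% aq H2O2, AcOH, 0 °C → rt
Reagents that add atoms: hydrogen peroxide, OO (the oxygen on C2'); trimethyl borate, COB(OC)OC (boron and methoxy groups in 14 only); TMPMgCl·LiCl, CC1(C)CCCC(C)(C)N1[Mg]Cl.[Li+].[Cl-] (MgCl in 11 and 13 only)
Why: Proposed new method: TMPMgCl·LiCl should remove C2-H of 7, its most acidic proton (an sp2 carbon bonded to O1, beside the 3-methoxy-bearing carbon and vinylogous to C4=O), and β-elimination of methoxide from the resulting 11 is ruled out, since a six-membered ring cannot hold the alkyne that would result. Me3SiCH2MgCl, chosen because it exchanges activated aryl iodides but adds only sluggishly to arynes and carbonyl groups, swaps the iodine of 10 for magnesium, Mg(OTf)Cl then leaves, and 12 results, in which the carbon that bore iodine (flanked by OBn) and the carbon that bore the triflate are triply bonded. Carbomagnesiation of 12 by 11 forms C2-C1' and leaves magnesium on C2' in 13, B(OMe)3 converts 13 into boronate 14, and H2O2 triggers the 1,2-shift of the aryl group from boron to oxygen that forms C2'-O at that same carbon. The closest known reaction type is the addition of aryl Grignard reagents, magnesium amides or magnesium thiolates to arynes with electrophilic trapping of the new ortho-arylmagnesium, and C2 metalation of chromones by TMP bases is likewise known; new here is a metalated chromone as the carbon nucleophile joined to an oxidative quench. Regioselectivity is the critical demand: 11 has to bond to the former C-OTf carbon, meta to oxygen, which the σ-acceptor benzyloxy group favours by widening the bond angle at that carbon (more p character, more electrophilic) and by stabilising the carbanion that develops beside it at C2'. No ring closes and no stereocentre forms; chemoselectivity rests on complete metalation without excess base and on slow addition of the activator, so that 11 is the dominant nucleophile whenever 12 is present.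

**Step 7**
Reactants: 15 2-[3-(benzyloxy)-2-hydroxyphenyl]-3,5,7,8-tetramethoxy-4H-chromen-4-one
Product: 16 5,2',3'-trihydroxy-3,7,8-trimethoxyflavone
Conditions: BCl3 (5 equiv), C6HMe5 (3 equiv), CH2Cl2, −78 → 0 °C; then 1 M aq HCl, THF, rt
Reagents that add atoms: none
Why: Lewis acid ether cleavage in two stages in one flask: BCl3 with pentamethylbenzene as a non-basic benzyl cation trap removes the aryl benzyl ether at low temperature, helped by the boron ester formed at the neighbouring 2'-oxygen, and on warming the six-membered boron chelate between C4=O and O5 lets chloride take the 5-methyl group, after which the carbonyl oxygen is occupied so that the 3-methoxy group and the unchelated 7- and 8-methoxy groups should stay.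

**Compound list**
1 | 1,2,3,5-tetramethoxybenzene | COc1cc(OC)c(OC)c(OC)c1 | starting material
2 | N,2-dimethoxy-N-methylacetamide | COCC(=O)N(C)OC | starting material
3 | (2,3,4,6-tetramethoxyphenyl)lithium | [Li]c1c(OC)cc(OC)c(OC)c1OC | intermediate
4 | 2-methoxy-1-(2,3,4,6-tetramethoxyphenyl)ethan-1-one | COCC(=O)c1c(OC)cc(OC)c(OC)c1OC | intermediate
5 | 1-(2-hydroxy-3,4,6-trimethoxyphenyl)-2-methoxyethan-1-one | COCC(=O)c1c(OC)cc(OC)c(OC)c1O | intermediate
6 | (Z)-3-(dimethylamino)-1-(2-hydroxy-3,4,6-trimethoxyphenyl)-2-methoxyprop-2-en-1-one (NMe2 trans to the acyl group) | CN(C)/C=C(\OC)C(=O)c1c(OC)cc(OC)c(OC)c1O | intermediate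
7 | 3,5,7,8-tetramethoxy-4H-chromen-4-one | COc1cc(OC)c2c(=O)c(OC)coc2c1OC | intermediate
8 | 2-iodoresorcinol (2-iodobenzene-1,3-diol) | Oc1cccc(O)c1I | starting material
9 | 3-(benzyloxy)-2-iodophenol | Oc1cccc(OCc2ccccc2)c1I | intermediate
10 | 3-(benzyloxy)-2-iodophenyl trifluoromethanesulfonate | O=S(=O)(Oc1cccc(OCc2ccccc2)c1I)C(F)(F)F | intermediate
11 | chloro(3,5,7,8-tetramethoxy-4-oxo-4H-chromen-2-yl)magnesium | COc1cc(OC)c2c(=O)c(OC)c([Mg]Cl)oc2c1OC | intermediate
12 | 3-(benzyloxy)benzyne (1-(benzyloxy)-2,3-didehydrobenzene) | C1#CC(OCc2ccccc2)=CC=C1 | intermediate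
13 | chloro[2-(benzyloxy)-6-(3,5,7,8-tetramethoxy-4-oxo-4H-chromen-2-yl)phenyl]magnesium | COc1cc(OC)c2c(=O)c(OC)c(-c3cccc(OCc4ccccc4)c3[Mg]Cl)oc2c1OC | intermediate
14 | dimethyl [2-(benzyloxy)-6-(3,5,7,8-tetramethoxy-4-oxo-4H-chromen-2-yl)phenyl]boronate | COc1cc(OC)c2c(=O)c(OC)c(-c3cccc(OCc4ccccc4)c3B(OC)OC)oc2c1OC | intermediate
15 | 2-[3-(benzyloxy)-2-hydroxyphenyl]-3,5,7,8-tetramethoxy-4H-chromen-4-one | COc1cc(OC)c2c(=O)c(OC)c(-c3cccc(OCc4ccccc4)c3O)oc2c1OC | intermediate
16 | 5,2',3'-trihydroxy-3,7,8-trimethoxyflavone | COc1cc(O)c2c(=O)c(OC)c(-c3cccc(O)c3O)oc2c1OC | target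

**Step count**
Total step count: 7. Longest linear sequence: 5 (steps 1, 2, 3, 6, 7).

**Steps most likely to fail**

**Step 6.**
- What may go wrong: the aryne may be intercepted by other nucleophiles in the flask (the free amine, the activator, the product Grignard reagent). Iodine may transfer from the aryne precursor to the organomagnesium species. The metalated chromone may self-condense. The C2' carbanion may be protonated before borylation.
- Fallback: it uses known chemistry, sets out from 7 and comes back at 16. Bought 3-bromocatechol is benzylated twice (BnBr, K2CO3, DMF) to 1,2-bis(benzyloxy)-3-bromobenzene F1. Compound 7 is zincated at C2 (TMPZnCl·LiCl, THF) to chloro(3,5,7,8-tetramethoxy-4-oxo-4H-chromen-2-yl)zinc F2. Negishi coupling of the two (Pd(OAc)2, SPhos, THF, 50 °C) gives 2-[2,3-bis(benzyloxy)phenyl]-3,5,7,8-tetramethoxy-4H-chromen-4-one F3. The conditions of step 7 then cleave both benzyl ethers and the 5-methyl ether to give 16.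

**Step 2.**
- What may go wrong: the ortho ether at C6 may be cleaved in place of the one at C2, which would lead into the 5,6,7-oxygenation series. The side-chain ether may also be attacked.
- Fallback: it sets out from 2 and comes back at 5. It removes the choice by using a symmetrical ketone and adding the missing oxygen afterwards. Bought 1,3,5-trimethoxybenzene is lithiated (n-BuLi, THF) to (2,4,6-trimethoxyphenyl)lithium F4, which is acylated with 2 to give 2-methoxy-1-(2,4,6-trimethoxyphenyl)ethan-1-one F5. BCl3 cleaves one of the two equivalent ortho ethers to give 1-(2-hydroxy-4,6-dimethoxyphenyl)-2-methoxyethan-1-one F6. Iodination ortho to the free phenol (I2, HIO3, aqueous EtOH) gives 1-(2-hydroxy-3-iodo-4,6-dimethoxyphenyl)-2-methoxyethan-1-one F7. Ullmann-type methoxylation (CuI, NaOMe, MeOH/DMF, heat) gives 5.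

**Step 7.**
- What may go wrong: the 3- or 8-methyl ether may be lost under the excess of BCl3 that the catechol demands. The benzyl cation may transfer to ring A. The boron chelates may be released incompletely.
- Fallback: it sets out from 7 and comes back at 16. It moves the demethylation to the simple chromone and ends with a neutral hydrogenolysis. Compound 7 is treated with BCl3 (1.1 equiv, CH2Cl2, −78 → 0 °C) to give 5-hydroxy-3,7,8-trimethoxy-4H-chromen-4-one F8. BnBr, K2CO3, DMF at 60 °C gives 5-(benzyloxy)-3,7,8-trimethoxy-4H-chromen-4-one F9. The sequence of step 6 with 10 then runs through [5-(benzyloxy)-3,7,8-trimethoxy-4-oxo-4H-chromen-2-yl]chloromagnesium F10, aryne 12, the C2'-arylmagnesium chloride F11 and the dimethyl arylboronate F12. This gives 5-(benzyloxy)-2-[3-(benzyloxy)-2-hydroxyphenyl]-3,7,8-trimethoxy-4H-chromen-4-one F13. H2, Pd/C in EtOAc/MeOH at rt removes both benzyl groups to give 16.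

**Further compounds**
F1 | step 6 | 1,2-bis(benzyloxy)-3-bromobenzene | Brc1cccc(OCc2ccccc2)c1OCc1ccccc1
F2 | step 6 | chloro(3,5,7,8-tetramethoxy-4-oxo-4H-chromen-2-yl)zinc | COc1cc(OC)c2c(=O)c(OC)c([Zn]Cl)oc2c1OC
F3 | step 6 | 2-[2,3-bis(benzyloxy)phenyl]-3,5,7,8-tetramethoxy-4H-chromen-4-one | COc1cc(OC)c2c(=O)c(OC)c(-c3cccc(OCc4ccccc4)c3OCc3ccccc3)oc2c1OC
F4 | step 2 | (2,4,6-trimethoxyphenyl)lithium | [Li]c1c(OC)cc(OC)cc1OC
F5 | step 2 | 2-methoxy-1-(2,4,6-trimethoxyphenyl)ethan-1-one | COCC(=O)c1c(OC)cc(OC)cc1OC
F6 | step 2 | 1-(2-hydroxy-4,6-dimethoxyphenyl)-2-methoxyethan-1-one | COCC(=O)c1c(O)cc(OC)cc1OC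
F7 | step 2 | 1-(2-hydroxy-3-iodo-4,6-dimethoxyphenyl)-2-methoxyethan-1-one | COCC(=O)c1c(OC)cc(OC)c(I)c1O
F8 | step 7 | 5-hydroxy-3,7,8-trimethoxy-4H-chromen-4-one | COc1cc(O)c2c(=O)c(OC)coc2c1OC
F9 | step 7 | 5-(benzyloxy)-3,7,8-trimethoxy-4H-chromen-4-one | COc1cc(OCc3ccccc3)c2c(=O)c(OC)coc2c1OC
F10 | step 7 | [5-(benzyloxy)-3,7,8-trimethoxy-4-oxo-4H-chromen-2-yl]chloromagnesium | COc1cc(OCc3ccccc3)c2c(=O)c(OC)c([Mg]Cl)oc2c1OC
F11 | step 7 | {2-(benzyloxy)-6-[5-(benzyloxy)-3,7,8-trimethoxy-4-oxo-4H-chromen-2-yl]phenyl}chloromagnesium | COc1cc(OCc3ccccc3)c2c(=O)c(OC)c(-c3cccc(OCc4ccccc4)c3[Mg]Cl)oc2c1OC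
F12 | step 7 | dimethyl {2-(benzyloxy)-6-[5-(benzyloxy)-3,7,8-trimethoxy-4-oxo-4H-chromen-2-yl]phenyl}boronate | COc1cc(OCc3ccccc3)c2c(=O)c(OC)c(-c3cccc(OCc4ccccc4)c3B(OC)OC)oc2c1OC
F13 | step 7 | 5-(benzyloxy)-2-[3-(benzyloxy)-2-hydroxyphenyl]-3,7,8-trimethoxy-4H-chromen-4-one | COc1cc(OCc3ccccc3)c2c(=O)c(OC)c(-c3cccc(OCc4ccccc4)c3O)oc2c1OC
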